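The trap in the earlier runs was to read a low E as a poor route: at the end of the zeta run E stood at 2.6 % while J had fallen to 44.4 %, so most of the lost J was held elsewhere.

| flask | J | X | Q | G | temperature | remark | time |
|---|---|---|---|---|---|---|---|
| alpha | 0.30 M | 1.8 equiv | 0.90 equiv | 0.90 equiv | 25 °C | run made earlier |  |
| zeta | 0.30 M | 1.8 equiv | 0.90 equiv | 1.4 equiv | 60 °C | run made earlier |  |
| beta | 0.45 M | 1.8 equiv | 0.90 equiv | 1.8 equiv | 25 °C | run made earlier |  |
| north-east | 0.30 M | 1.80 equiv | 0.900 equiv | 1.80 equiv | 50 °C |  | 1.0 h |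
| south | 0.30 M | 1.80 equiv | 0.900 equiv | 1.80 equiv | 30 °C |  | 1.0 h |
| east | 0.30 M | 1.80 equiv | 0.900 equiv | 1.80 equiv | 70 °C |  | 1.0 h |
| west | 0.30 M | 1.80 equiv | 0.900 equiv | 1.80 equiv | 90 °C |  | 1.0 h |

alpha run (percent of the J charged)

| time / h | E / % | J / % |
|---|---|---|
| 0.833 | 0.2 | 96.0 |
| 1.50 | 0 | 93.7 |
| 2.50 | 0 | 89.7 |
| 3.00 | 0.2 | 87.6 |
| 5.00 | 0 | 80.7 |

zeta run (percent of the J charged)

| time / min | E / % | J / % |
|---|---|---|
| 4.00 | 0.2 | 93.0 |
| 6.00 | 0.6 | 90.1 |
| 12.0 | 0 | 81.2 |
| 25.0 | 0.9 | 65.3 |
| 50.0 | 2.6 | 44.4 |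

beta run (percent of the J charged)

| time / h | E / % | J / % |
|---|---|---|
| 0.333 | 0.3 | 98.0 |
| 1.00 | 0 | 93.6 |
| 1.50 | 0.4 | 90.0 |
| 3.00 | 0.3 | 82.0 |
| 5.00 | 0.5 | 72.8 |

(scatter of a reading: 0.3 percentage points)

- percentages count the J that a species holds: one Z counts as two
- the analysis behind the earlier runs scatters by 0.3 percentage points, standard deviation
- reactions considered so far: J + D -> Z; J + X -> L; G + D <-> E; Q + L -> D

- the best flask by amount of E, in percent of the J charged; "all alike" if 1.5 percentage points covers them all (north-east / south / east / west / all alike)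
- amount of E at the end, in percent of the J charged, north-east
- amount of E at the end, in percent of the J charged, south
- amount of E at the end, in percent of the J charged, east
- amount of E at the end, in percent of the J charged, west

The listed reactions put E at the end of a chain: J with X gives L, L with Q gives D, and D goes to E with G or to Z with J. So J competes with G for D as long as J stands, and I wanted to know how far J had fallen in each flask.

The alpha run lost J at 0.0429 h⁻¹, which I read as pseudo-first-order with c_X taken at its start. The beta run over the alpha run gave a ratio of 1.48, close to the rise in c_X of 1.50, although G differed, so I set the zeta run beside the alpha run despite its different G. Its fourth reading gave 1.02 h⁻¹, and the pair gave an apparent activation energy of 74.8 kJ mol⁻¹.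

Working in powers of ten, I carried this rate to west and got 4.14. This is the J clock: the powers of ten by which J falls in the time of the flask at the extrapolated rate. East came to 0.976, but north-east and south to 0.193 and 0.0306, far less than east. So my own reckoning pointed to west as best; the clock counts J, so it gave me no figure for E.

The forecast named west, with 1.3 % for north-east, 0.1 % for south, 9 % for east and 20 % for west, holding that “E comes late, as J runs down”.

The flasks gave 0.840 % for north-east, 0.00593 % for south, 19.9 % for east and 63.8 % for west, so west was best.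

    J + D → Z (k = 0.0560 L mol⁻¹ min⁻¹, Ea = 80.0 kJ mol⁻¹)
    J + X → L (k = 0.0780 L mol⁻¹ min⁻¹, Ea = 76.0 kJ mol⁻¹)
    G + D ⇌ E (K = 84.0 L mol⁻¹, k = 0.0330 L mol⁻¹ min⁻¹, Ea = 69.0 kJ mol⁻¹, ΔH = 42.0 kJ mol⁻¹)
    Q + L → D (k = 0.210 L mol⁻¹ min⁻¹, Ea = 73.0 kJ mol⁻¹)
    (constants at 70 °C)

West fell by 3.02 powers of ten of J, fewer than the clock's 4.14, with X at 49.5 % of its charge. In west, the forward use of D by G over its use by J rose from 1.6 at 0.0651 h to 580 at 1.00 h.

For the west flask read at 15 min, the clock gives 1.03, close to east's 0.976, so I expected it to stand like east at its end. It held 19.7 % E and 12.1 % J, against 19.9 % and 14.3 % in east.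

The runs were computed on assumed constants; the scatter is artificial.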